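**Retrosynthetic overview** (ring numbering: O1, C2 lactone carbonyl, C3 butyl-bearing, C4 bromine-bearing, C5, exocyclic C6)

1. Enabling feature: the O1–C2(=O) segment of the furan-2(5H)-one ring is a hidden CO2. The remaining C3–C4–C5=C6 chain plus the butyl group is the skeleton of oct-1-yn-3-one, with C3 as the donor α-carbon, C4 as the ketone carbon and C5/C6 as the acceptor alkyne.
2. C6–Br (twice) is traced back to a C6–SiMe3/C6–H vinylsilane by ipso-bromodesilylation followed by Br2 addition and HBr loss. C4–Br is traced back to the C4–OH of a tetronic acid.
3. C2–C3 and O1–C5 are cut together, giving 1-(trimethylsilyl)oct-1-yn-3-one plus CO2. The forward reaction is a silver-catalysed formal (3+2) carboxylative 5-exo-dig cyclisation.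
4. The silyl ynone comes from hexanoyl chloride and bis(trimethylsilyl)acetylene. The silyl cap is a temporary protecting and directing group that leaves in the last step.
5. Ring order: the molecule has one ring, and the key step makes it complete with the butyl group, the C4 handle and the exocyclic alkene.

Key step: step 2

Remark on the chemistry: the target has no stereocentre, and C6 carries two identical substituents. The alkene geometries given for 6, 7 and 8 are the expected ones and do not affect the final product.

**Step 1**
Reactants: 1 hexanoyl chloride; 2 bis(trimethylsilyl)acetylene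
Product: 3 1-(trimethylsilyl)oct-1-yn-3-one
Conditions: AlCl3 (1.1 equiv), CH2Cl2, 0 °C; then ice/1 M HCl
Reagents that add atoms: none
Why: Friedel–Crafts-type acylative ipso-desilylation of a bis-silyl alkyne stops cleanly after one acylation, because the resulting ynone is deactivated towards a second attack.

**Step 2**
Reactants: 3 1-(trimethylsilyl)oct-1-yn-3-one; 4 carbon dioxide
Product: 6 (Z)-3-butyl-4-hydroxy-5-[(trimethylsilyl)methylidene]furan-2(5H)-one, via β-keto carboxylate 5 (not isolated)
Conditions: CO2 (1.0 MPa), AgOBz (10 mol %), MTBD (2 equiv), 4 Å MS, dry MeCN, 25 °C; then cold 1 M HCl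
Reagents that add atoms: none
Why: MTBD reversibly enolises 3 at its only enolisable position (the other flank of the ketone is the alkyne) and the enolate carbon attacks CO2 to give 5 (new C–C bond), after which Ag(I) π-activates the alkyne, the carboxylate oxygen adds anti to the ketone-side alkyne carbon (new O–C bond), and protodeargentation and enolisation give the tetronate, so that overall the C–C–C unit of the ynone and one C=O of CO2 combine in a formal (3+2) annulation. The closest known reaction type is the silver-catalysed carboxylative cyclisation of conjugated ynones and other alkynyl ketones with CO2 under amidine or guanidine base, which gives 5-ylidene tetronic acids. The single ring closes in the 5-exo-dig mode. No stereocentre is formed, and the Z geometry of the exocyclic alkene follows from anti oxyargentation and stereoretentive protonolysis. The step needs C- over O-carboxylation, which is secured because carboxylation and decarboxylation are reversible while cyclisation to the acidic, immediately deprotonated tetronate is an irreversible sink, and it needs 5-exo over 6-endo (4-hydroxy-2-pyranone) closure, which Ag(I) favours and the silyl cap reinforces by shielding the distal carbon and stabilising positive charge at the carbon β to silicon. The same cap suppresses the silver acetylide formation and the conjugate addition of base that a terminal ynone would suffer.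

**Step 3**
Reactants: 6 (Z)-3-butyl-4-hydroxy-5-[(trimethylsilyl)methylidene]furan-2(5H)-one
Product: 7 (Z)-4-bromo-3-butyl-5-[(trimethylsilyl)methylidene]furan-2(5H)-one
Conditions: (COBr)2 (1.3 equiv), DMF (1.3 equiv), CH2Cl2, 0 °C → rt
Reagents that add atoms: oxalyl bromide, O=C(Br)C(=O)Br
Why: Vilsmeier-type activation of the vinylogous acid OH as an O-iminium leaving group, followed by bromide addition–elimination at C4, is the standard conversion of tetronic acids into 4-bromobutenolides, and C3 is blocked by the butyl group against side reactions.

**Step 4**
Reactants: 7 (Z)-4-bromo-3-butyl-5-[(trimethylsilyl)methylidene]furan-2(5H)-one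
Product: 10 4-bromo-3-butyl-5-(dibromomethylidene)furan-2(5H)-one (target), via bromomethylidene lactone 8 (not isolated), via tetrabromide 9 (not isolated)
Conditions: Br2 (2.3 equiv), CH2Cl2, 0 °C → rt, dark; evaporate; then Et3N (1.5 equiv), CH2Cl2, 0 °C
Reagents that add atoms: bromine, BrBr
Why: Electrophilic ipso-bromodesilylation of the vinylsilane (the C5 cation is stabilised by O1 and the β-silicon, so retention to Z-8 is expected) is followed by ionic Br2 addition to the same exocyclic enol-ester alkene, the only nucleophilic π bond, and then by E2 loss of the acidic CHBr2 hydrogen and the tertiary C5 bromide, a bromine addition/dehydrobromination sequence well established for 5-methylidene butenolides, in which the racemic C5 stereocentre of 9 is destroyed again.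

**Compound list**
1 | hexanoyl chloride | CCCCCC(=O)Cl | starting material
2 | bis(trimethylsilyl)acetylene | C[Si](C)(C)C#C[Si](C)(C)C | starting material
3 | 1-(trimethylsilyl)oct-1-yn-3-one | CCCCCC(=O)C#C[Si](C)(C)C | intermediate
4 | carbon dioxide | O=C=O | starting material
5 | 2-butyl-3-oxo-5-(trimethylsilyl)pent-4-ynoic acid, present as its MTBD-H+ carboxylate (racemic, configurationally labile, not isolated) | CCCCC(C(=O)O)C(=O)C#C[Si](C)(C)C | intermediate
6 | (Z)-3-butyl-4-hydroxy-5-[(trimethylsilyl)methylidene]furan-2(5H)-one | CCCCC1=C(O)/C(=C/[Si](C)(C)C)OC1=O | intermediate
7 | (Z)-4-bromo-3-butyl-5-[(trimethylsilyl)methylidene]furan-2(5H)-one | CCCCC1=C(Br)/C(=C/[Si](C)(C)C)OC1=O | intermediate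
8 | (Z)-4-bromo-5-(bromomethylidene)-3-butylfuran-2(5H)-one (not isolated) | CCCCC1=C(Br)/C(=C/Br)OC1=O | intermediate
9 | 4,5-dibromo-3-butyl-5-(dibromomethyl)furan-2(5H)-one (racemic, not isolated) | CCCCC1=C(Br)C(Br)(C(Br)Br)OC1=O | intermediate
10 | 4-bromo-3-butyl-5-(dibromomethylidene)furan-2(5H)-one | CCCCC1=C(Br)C(=C(Br)Br)OC1=O | target

**Total step count:** 4. **Longest linear sequence:** 4 steps.

**Steps most likely to fail**

**Step 2.** The silyl cap may be lost from the ynone before ring closure through base- or silver-assisted protodesilylation. The guanidine may add in a conjugate sense. Back-decarboxylation may outrun cyclisation for a purely aliphatic enolate.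

The fallback sets out from 1 and comes back at 6. It brings the carboxyl carbon in with the hexanoate and closes only the O–C bond catalytically, in a base-free medium.
- Compound 1 is esterified with tert-butanol (pyridine, DMAP, CH2Cl2) to tert-butyl hexanoate F1.
- The lithium enolate of this ester (LDA, THF, −78 °C) undergoes a crossed Claisen condensation with commercial ethyl 3-(trimethylsilyl)propiolate. The silyl group blocks conjugate addition. The product is tert-butyl 2-butyl-3-oxo-5-(trimethylsilyl)pent-4-ynoate F2.
- A cationic gold(I) catalyst (Ph3PAuNTf2, CH2Cl2, rt) then triggers 5-exo-dig attack of the ester carbonyl oxygen on the alkyne. The tert-butyl group is lost and 6 should result.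

**Step 4.** The second bromine addition to the electron-poor bromodienolide may stall or reverse. The amine may debrominate rather than dehydrobrominate. Radical bromination may start at the allylic CH2 of the butyl chain.

The fallback sets out from 7 and comes back at 10. It replaces base-induced elimination by bromohydrin formation and acid dehydration.
- Compound 7 is treated with NBS (2.2 equiv) in MeCN/H2O at 0 °C → rt. Ipso-bromodesilylation gives 8 in passing. Irreversible capture of the second bromo-oxocarbenium ion by water should then give the pseudo-acid 4-bromo-3-butyl-5-(dibromomethyl)-5-hydroxyfuran-2(5H)-one F4.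
- This pseudo-acid is dehydrated with P2O5 in refluxing CH2Cl2 (or with concentrated H2SO4) to 10.

**Step 3.** The liberated HBr may protodesilylate the vinylsilane. Bromide addition–elimination may be slow at C4, which is flanked by the butyl group and the ylidene unit.

The fallback sets out from 6 and comes back at 7. It is an acid-free sulfonate activation followed by halide exchange.
- Compound 6 is converted with Tf2O and iPr2NEt (CH2Cl2, −78 °C) into (Z)-4-butyl-5-oxo-2-[(trimethylsilyl)methylidene]-2,5-dihydrofuran-3-yl trifluoromethanesulfonate F3.
- LiBr (THF or acetone, rt to 40 °C) then displaces the triflate by vinylic addition–elimination to give 7.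

**Further compounds**
F1 | step 2 | tert-butyl hexanoate | CCCCCC(=O)OC(C)(C)C
F2 | step 2 | tert-butyl 2-butyl-3-oxo-5-(trimethylsilyl)pent-4-ynoate (racemic) | CCCCC(C(=O)OC(C)(C)C)C(=O)C#C[Si](C)(C)C
F3 | step 3 | (Z)-4-butyl-5-oxo-2-[(trimethylsilyl)methylidene]-2,5-dihydrofuran-3-yl trifluoromethanesulfonate | CCCCC1=C(OS(=O)(=O)C(F)(F)F)/C(=C/[Si](C)(C)C)OC1=O
F4 | step 4 | 4-bromo-3-butyl-5-(dibromomethyl)-5-hydroxyfuran-2(5H)-one (racemic) | CCCCC1=C(Br)C(O)(C(Br)Br)OC1=O
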